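**Retrosynthetic overview**
- Triphloroethol A comes from global O-demethylation of a trimeric hexamethyl ether that carries one free OH on ring C.
- The ring B–O–ring C bond is cut to a dimeric phenol plus a 3,5-dimethoxy ortho-quinone diazide (proposed Rh-carbene O–H insertion; ring C arrives with its ortho OH already free).
- The ring A–O–ring B bond is cut the same way: 3,5-dimethoxyphenol plus the same quinone diazide. Each insertion unmasks the phenol needed for the next, so the chain grows A → A–B → A–B–C.
- The quinone diazide comes from 2-amino-3,5-dimethoxyphenol, made from 1,3,5-trimethoxy-2-nitrobenzene by chelation-directed mono-demethylation and nitro reduction.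
- No ring is formed; all three benzene rings are bought.

Assumption: the target has no stereocentre and no isolable stereogenic axis, so "single enantiomer" is taken to mean the achiral compound as drawn.

**Route**

Step 1
Reactants: 1 1,3,5-trimethoxy-2-nitrobenzene
Product: 2 3,5-dimethoxy-2-nitrophenol
Conditions: BCl3 (1.2 equiv, 1 M in CH2Cl2), CH2Cl2, −78 °C → 0 °C, 2 h; then ice-water
Reagents that add atoms: none
Why: Chelation-directed Lewis-acid ether cleavage: boron bound to a nitro oxygen delivers chloride only to an ortho O-methyl (the two ortho groups are equivalent, the para one is out of reach), and the resulting aryloxyboron chelate deactivates the ring toward a second cleavage; no stereocentre is formed.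

Step 2
Reactants: 2 3,5-dimethoxy-2-nitrophenol
Product: 3 2-amino-3,5-dimethoxyphenol
Conditions: H2 (1 atm), 10% Pd/C, EtOAc, rt, 3 h; filtered through Celite under Ar, concentrated, used at once
Reagents that add atoms: none
Why: Catalytic hydrogenation of a nitroarene to the aniline is clean here because aryl ethers and the phenol are inert to Pd/H2; the air-sensitive aminophenol is not stored.

Step 3
Reactants: 3 2-amino-3,5-dimethoxyphenol
Product: 5 2-diazo-3,5-dimethoxycyclohexa-3,5-dien-1-one, via diazonium tetrafluoroborate 4 (not isolated)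
Conditions: t-BuONO (1.1 equiv), HBF4 (48% aq, 1.2 equiv), EtOH, 0 °C, 30 min; then CH2Cl2/sat. aq NaHCO3, 0 °C, dark; dried, concentrated cold, stored at −20 °C in the dark (small scale, blast shield)
Reagents that add atoms: tert-butyl nitrite, CC(C)(C)ON=O
Why: Diazotisation of an ortho-aminophenol followed by deprotonation of the acidic ortho-hydroxy diazonium ion is the textbook route to ortho-quinone diazides, and the strongly acidic medium keeps the amine protonated so the ring is protected from C-nitrosation and azo coupling.

Step 4
Reactants: 6 3,5-dimethoxyphenol; 5 2-diazo-3,5-dimethoxycyclohexa-3,5-dien-1-one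
Product: 7 2-(3,5-dimethoxyphenoxy)-3,5-dimethoxyphenol
Conditions: Rh2(esp)2 (1 mol%), 4 Å MS, PhCF3, 60 °C, dark, Ar; 6 (3 equiv) in the flask, 5 (1 equiv) added over 6 h by syringe pump; excess 6 recovered on silica
Reagents that add atoms: none
Why: Proposed new method: Rh(II) attacks the methoxy-activated diazo carbon of 5 and loses N2 to give an ortho-quinoid Rh carbene, the phenol oxygen of 6 adds to the carbene carbon to form an oxonium ylide, and loss of Rh with proton transfer to the neighbouring carbonyl oxygen restores aromaticity and gives the 2-aryloxyphenol (formal O–H insertion, driven by aromatisation; the 3- and 5-methoxy donors tame the carbene so O-attack should win over Wolff ring contraction and arene C–H attack, and excess 6 with slow addition suppresses a second insertion into the more hindered OH of 7); the closest known reaction type is Rh(II)-carbene O–H insertion of phenols with 2-diazo-1,3-dicarbonyl compounds together with Rh-catalysed C–H and N–H arylations by quinone diazides, and its use with an electron-rich 3,5-dialkoxy ortho-quinone diazide to make ortho-oxygenated diaryl ethers is, as far as I know, not described; no stereocentre is formed.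

Step 5
Reactants: 7 2-(3,5-dimethoxyphenoxy)-3,5-dimethoxyphenol; 5 2-diazo-3,5-dimethoxycyclohexa-3,5-dien-1-one
Product: 8 2-[2-(3,5-dimethoxyphenoxy)-3,5-dimethoxyphenoxy]-3,5-dimethoxyphenol
Conditions: Rh2(esp)2 (2 mol%), 4 Å MS, PhCF3, 70 °C, dark, Ar; 7 (2 equiv) in the flask, 5 (1 equiv) added over 8 h by syringe pump; excess 7 recovered and recycled
Reagents that add atoms: none
Why: Proposed new method: the same Rh-carbene O–H insertion as in step 4, now with the ortho-aryloxy phenol 7 as O-nucleophile; carbene capture by a lone pair tolerates crowding far better than a metal-centred reductive elimination, so the tri-ortho-oxygenated ether should form under neutral conditions, with ring C arriving at the correct oxidation level and its ortho OH free; the closest known reaction type is Rh(II)-carbene O–H insertion of hindered phenols with diazocarbonyl compounds, and this iterative use on a quinone diazide is untested; no stereocentre is formed.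

Step 6
Reactants: 8 2-[2-(3,5-dimethoxyphenoxy)-3,5-dimethoxyphenoxy]-3,5-dimethoxyphenol
Product: 9 triphloroethol A (2-[2-(3,5-dihydroxyphenoxy)-3,5-dihydroxyphenoxy]benzene-1,3,5-triol)
Conditions: BBr3 (12 equiv), CH2Cl2, −78 °C → rt, 18 h; then H2O, 0 °C; EtOAc extraction; Sephadex LH-20 (MeOH) under Ar
Reagents that add atoms: none
Why: BBr3 demethylation cleaves each aryl methyl ether by bromide SN2 attack on the O-methyl of the borane adduct, while the diaryl ether C(sp2)–O bonds have no such pathway and survive; the molecule has no stereocentre to scramble.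

**Compound list**
1 | 1,3,5-trimethoxy-2-nitrobenzene | COc1cc(OC)c([N+](=O)[O-])c(OC)c1 | starting material
2 | 3,5-dimethoxy-2-nitrophenol | COc1cc(O)c([N+](=O)[O-])c(OC)c1 | intermediate
3 | 2-amino-3,5-dimethoxyphenol | COc1cc(O)c(N)c(OC)c1 | intermediate
4 | 2-hydroxy-4,6-dimethoxybenzenediazonium tetrafluoroborate | COc1cc(O)c([N+]#N)c(OC)c1.F[B-](F)(F)F | intermediate (not isolated)
5 | 2-diazo-3,5-dimethoxycyclohexa-3,5-dien-1-one (ortho-quinone diazide) | O=C1C=C(OC)C=C(OC)C1=[N+]=[N-] | intermediate
6 | 3,5-dimethoxyphenol | COc1cc(O)cc(OC)c1 | starting material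
7 | 2-(3,5-dimethoxyphenoxy)-3,5-dimethoxyphenol | COc1cc(O)c(Oc2cc(OC)cc(OC)c2)c(OC)c1 | intermediate
8 | 2-[2-(3,5-dimethoxyphenoxy)-3,5-dimethoxyphenoxy]-3,5-dimethoxyphenol | COc1cc(Oc2c(O)cc(OC)cc2OC)c(Oc2cc(OC)cc(OC)c2)c(OC)c1 | intermediate
9 | triphloroethol A | Oc1cc(O)cc(Oc2c(O)cc(O)cc2Oc2c(O)cc(O)cc2O)c1 | target

**Step count**
Total steps: 6. Longest linear sequence: 6 (1 → 2 → 3 → 5 → 7 → 8 → 9; compound 5 is used in steps 4 and 5).

**Three steps most likely to fail, with fallbacks**

Step 4 (proposed new step). The risks are C-attack of the carbene on the very nucleophilic ring of 6, Wolff-type ring contraction, and a second insertion into the OH of 7. The fallback uses known chemistry, sets out from 6 and comes back at 7. Phenol 6 is coupled with commercial 2-bromo-3,5-dimethoxybenzaldehyde (COc1cc(OC)c(Br)c(C=O)c1) in an ortho-carbonyl-assisted Ullmann ether synthesis (CuI 10 mol%, N,N-dimethylglycine 30 mol%, Cs2CO3, dioxane, 100 °C) to give 2-(3,5-dimethoxyphenoxy)-3,5-dimethoxybenzaldehyde F1. Baeyer–Villiger (Dakin-type) oxidation with mCPBA and NaHCO3 in CH2Cl2 at 0 °C → rt, where the ortho-aryloxy aryl group migrates, gives 2-(3,5-dimethoxyphenoxy)-3,5-dimethoxyphenyl formate F2. Methanolysis (K2CO3, MeOH, rt) then gives 7.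

Step 5 (proposed new step, more hindered). Beyond the risks of step 4, product 8 carries an OH much like that of 7 and can take up another carbene, so the yield depends on excess 7 and slow addition. The fallback uses known chemistry, sets out from 7 and comes back at 8. Phenol 7 and 2-bromo-3,5-dimethoxybenzaldehyde are coupled under hindered-phenol Ullmann conditions (CuI 20 mol%, picolinic acid 40 mol%, K3PO4, DMSO, 100 °C) to give 2-[2-(3,5-dimethoxyphenoxy)-3,5-dimethoxyphenoxy]-3,5-dimethoxybenzaldehyde F3. Baeyer–Villiger oxidation (mCPBA, NaHCO3, CH2Cl2) gives 2-[2-(3,5-dimethoxyphenoxy)-3,5-dimethoxyphenoxy]-3,5-dimethoxyphenyl formate F4. K2CO3 in MeOH then gives 8, with the ring C OH in the same place as from the carbene route.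

Step 3. The very electron-rich aminophenol 3 may be oxidised or C-nitrosated by the nitrite, or the diazonium ion may azo-couple before it is deprotonated. The fallback avoids the amine and nitrosating agents altogether, sets out from 6 and comes back at 5. Phenol 6 is ortho-oxidised with IBX (DMF, rt) to 3,5-dimethoxycyclohexa-3,5-diene-1,2-dione F5. This is condensed with tosylhydrazide (MeOH, 0 °C) at C2, the more ketone-like carbonyl (C1 is a vinylogous ester through the 5-methoxy group), to give N'-(2,4-dimethoxy-6-oxocyclohexa-2,4-dien-1-ylidene)-4-methylbenzenesulfonohydrazide F6. Et3N in CH2Cl2 at 0 °C then eliminates toluenesulfinate (Bamford–Stevens-type) to give 5. The regiochemistry of the condensation is predicted, not established, and must be confirmed before use (for example by reducing a sample to the known phenol pattern).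

**Further compounds**
F1 | step 4 | 2-(3,5-dimethoxyphenoxy)-3,5-dimethoxybenzaldehyde | COc1cc(C=O)c(Oc2cc(OC)cc(OC)c2)c(OC)c1
F2 | step 4 | 2-(3,5-dimethoxyphenoxy)-3,5-dimethoxyphenyl formate | COc1cc(OC=O)c(Oc2cc(OC)cc(OC)c2)c(OC)c1
F3 | step 5 | 2-[2-(3,5-dimethoxyphenoxy)-3,5-dimethoxyphenoxy]-3,5-dimethoxybenzaldehyde | COc1cc(Oc2c(C=O)cc(OC)cc2OC)c(Oc2cc(OC)cc(OC)c2)c(OC)c1
F4 | step 5 | 2-[2-(3,5-dimethoxyphenoxy)-3,5-dimethoxyphenoxy]-3,5-dimethoxyphenyl formate | COc1cc(Oc2c(OC=O)cc(OC)cc2OC)c(Oc2cc(OC)cc(OC)c2)c(OC)c1
F5 | step 3 | 3,5-dimethoxycyclohexa-3,5-diene-1,2-dione | O=C1C=C(OC)C=C(OC)C1=O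
F6 | step 3 | N'-(2,4-dimethoxy-6-oxocyclohexa-2,4-dien-1-ylidene)-4-methylbenzenesulfonohydrazide | Cc1ccc(cc1)S(=O)(=O)NN=C1C(=O)C=C(OC)C=C1OC
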